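**Strategy.** Everything rests on disconnecting the aryl ether bond O1–C8a in the pyran ring of the 7-hydroxyisoflavan unit that has no C4 substituent. Because the C7 hydroxyl of its ring A is para to C4a, this ring can be carried as a plain para-alkylphenol: oxidative dearomatisation gives a 4-methoxycyclohexa-2,5-dienone, the side-chain primary alcohol adds 6-exo to a dienone β-carbon (the future C8a) and loss of methanol rearomatises, a formal meta C–H etherification that closes the chroman in one operation. The precursor is an acyclic (R)-2-aryl-3-(4-hydroxyphenyl)propan-1-ol from an Evans alkylation; the trans-3,4-diarylchroman is then grown from the acetal on the central ring.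

Key step: step 8

Remark: silyl ether 10 is taken as a purchasable building block. Both C3 centres use the same (R)-4-benzyloxazolidin-2-one, because both C–C bond formations occur on the chelated enolate face away from the auxiliary benzyl group.

Step 1
Reactants: 1 methyl 2-(3,5-dihydroxyphenyl)acetate
Product: 2 methyl 2-(2-formyl-3,5-dihydroxyphenyl)acetate
Conditions: POCl3, DMF, MeCN, 0 °C → rt; then H2O, 50 °C
Reagents that add atoms: N,N-dimethylformamide CN(C)C=O; water O
Why: Vilsmeier–Haack formylation of the resorcinol ring should occur at the carbon flanked by the side chain and one hydroxyl (ortho/para to both OH groups, as with orcinol) and not between the two hydroxyls.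

Step 2
Reactants: 2 methyl 2-(2-formyl-3,5-dihydroxyphenyl)acetate
Product: 3 methyl 2-[5-(benzyloxy)-2-formyl-3-hydroxyphenyl]acetate
Conditions: BnBr (1.05 equiv), NaHCO3, MeCN, 70 °C
Reagents that add atoms: benzyl bromide BrCc1ccccc1
Why: Williamson etherification; the hydroxyl para to the formyl group is the more acidic and is not held in the hydrogen bond to the carbonyl, so a weak base should benzylate it selectively.

Step 3
Reactants: 3 methyl 2-[5-(benzyloxy)-2-formyl-3-hydroxyphenyl]acetate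
Product: 4 methyl 2-[5-(benzyloxy)-2-formyl-3-methoxyphenyl]acetate
Conditions: MeI, K2CO3, DMF, rt
Reagents that add atoms: iodomethane CI
Why: Williamson methylation of the remaining chelated ortho-hydroxyl, which fixes the methoxy group next to the carbon that becomes C4 of the upper chroman.

Step 4
Reactants: 4 methyl 2-[5-(benzyloxy)-2-formyl-3-methoxyphenyl]acetate
Product: 6 lithium 2-[5-(benzyloxy)-2-(dimethoxymethyl)-3-methoxyphenyl]acetate, via acetal ester 5 (not isolated)
Conditions: HC(OMe)3, camphorsulfonic acid (cat.), MeOH, rt; then LiOH (1.05 equiv), THF/H2O, rt; evaporate without acidification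
Reagents that add atoms: trimethyl orthoformate COC(OC)OC; lithium hydroxide [Li+].[OH-]
Why: acid-catalysed acetalisation turns the aldehyde into the dimethyl acetal that later serves as the electrophile, and saponification gives the carboxylate, kept as its lithium salt so that the acid-labile acetal never meets a free carboxylic acid.

Step 5
Reactants: 6 lithium 2-[5-(benzyloxy)-2-(dimethoxymethyl)-3-methoxyphenyl]acetate; 7 (R)-4-benzyloxazolidin-2-one
Product: 9 (R)-4-benzyl-3-{2-[5-(benzyloxy)-2-(dimethoxymethyl)-3-methoxyphenyl]acetyl}oxazolidin-2-one, via mixed pivalic anhydride 8 (not isolated)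
Conditions: t-BuCOCl, THF, −20 °C; then 7, LiCl, Et3N, rt
Reagents that add atoms: none
Why: N-acylation of the oxazolidinone through the mixed pivalic anhydride under LiCl/Et3N, a mild route to the Evans imide that leaves the acetal intact.

Step 6
Reactants: 9 (R)-4-benzyl-3-{2-[5-(benzyloxy)-2-(dimethoxymethyl)-3-methoxyphenyl]acetyl}oxazolidin-2-one; 10 [4-(bromomethyl)phenoxy](tert-butyl)dimethylsilane
Product: 11 (R)-4-benzyl-3-{(2R)-2-[5-(benzyloxy)-2-(dimethoxymethyl)-3-methoxyphenyl]-3-[4-(tert-butyldimethylsilyloxy)phenyl]propanoyl}oxazolidin-2-one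
Conditions: NaN(SiMe3)2, THF, −78 °C; then 10, −78 → −40 °C
Reagents that add atoms: none
Why: Evans asymmetric alkylation; the chelated Z-sodium enolate should be benzylated on the face away from the auxiliary benzyl group, which sets the future C3 of the lower chroman as R.

Step 7
Reactants: 11 the alkylated imide
Product: 13 4-{(2R)-2-[5-(benzyloxy)-2-(dimethoxymethyl)-3-methoxyphenyl]-3-hydroxypropyl}phenol, via silyl ether alcohol 12 (not isolated)
Conditions: LiBH4, MeOH (1 equiv), THF, 0 °C; then Bu4NF, rt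
Reagents that add atoms: none
Why: reductive cleavage of the imide to the primary alcohol, then fluoride desilylation of the aryl silyl ether in the same flask; neither reagent should touch the acetal or the stereocentre.

Step 8
Reactants: 13 4-{(2R)-2-[5-(benzyloxy)-2-(dimethoxymethyl)-3-methoxyphenyl]-3-hydroxypropyl}phenol
Product: 16 (3R)-3-[5-(benzyloxy)-2-(dimethoxymethyl)-3-methoxyphenyl]chroman-7-ol, via methoxydienone 14 (not isolated), via oxa-Michael adduct 15 (not isolated)
Conditions: PhI(OAc)2, K2CO3, MeOH, 0 °C → rt; then HCl/MeOH, HC(OMe)3, 40 °C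
Reagents that add atoms: none
Why: PhI(OAc)2 should oxidise the only free phenol through an aryloxy-iodane to a phenoxonium equivalent that methanol traps at the para carbon (future C4a), giving the 4-methoxycyclohexa-2,5-dienone 14; under the carbonate base the side-chain alkoxide adds to a dienone β-carbon in an oxa-Michael reaction (O1–C8a formed, 15), and acid then enolises the ketone and expels methanol from C4a to restore the aromatic ring with the new oxygen meta to the C7 hydroxyl. The closest known reaction type is the oxidative dearomatisation of para-alkylphenols to quinol ethers followed by hetero-Michael addition and rearomatisation (formal meta-functionalisation of phenols, and the intramolecular oxa-Michael cyclisations of quinols). The pyran ring closes in a 6-exo-trig mode. No new stereocentre survives, since the two ring-fusion centres of 15 (cis by geometry) are erased on aromatisation and C3 is not involved. The step needs chemoselective oxidation of the phenol over the benzyl- and methyl-protected ring and a single site of C–O bond formation: the first is secured by the much lower oxidation potential of the free phenol and by methanol as trapping solvent, the second by the fact that both β-carbons of the symmetric dienone lead to the same 7-hydroxychroman. The carbonate buffer should keep the dimethyl acetal from exchanging with the free alcohol before the Michael addition, and orthoformate should keep it intact in the acidic stage.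

Step 9
Reactants: 16 (3R)-3-[5-(benzyloxy)-2-(dimethoxymethyl)-3-methoxyphenyl]chroman-7-ol
Product: 17 (3R)-7-(benzyloxy)-3-[5-(benzyloxy)-2-(dimethoxymethyl)-3-methoxyphenyl]chroman
Conditions: BnBr, K2CO3, DMF, rt
Reagents that add atoms: benzyl bromide BrCc1ccccc1
Why: Williamson benzylation of the new phenol, so that it cannot compete in the later Mitsunobu step and all phenols carry one hydrogenolysable group.

Step 10
Reactants: 18 1-(2-hydroxy-4,5-dimethoxyphenyl)ethan-1-one
Product: 19 1-[2-(benzyloxy)-4,5-dimethoxyphenyl]ethan-1-one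
Conditions: BnBr, K2CO3, DMF, 60 °C
Reagents that add atoms: benzyl bromide BrCc1ccccc1
Why: Williamson benzylation of the hydrogen-bonded ortho-hydroxyl of the acetophenone.

Step 11
Reactants: 19 1-[2-(benzyloxy)-4,5-dimethoxyphenyl]ethan-1-one
Product: 21 2-[2-(benzyloxy)-4,5-dimethoxyphenyl]acetic acid, via thiomorpholide 20 (not isolated)
Conditions: S8, morpholine, 130 °C; then KOH, EtOH/H2O, reflux; then HCl
Reagents that add atoms: potassium hydroxide [K+].[OH-]; water O
Why: the Willgerodt–Kindler reaction moves the oxidised carbon to the chain terminus as the thioamide, and basic hydrolysis should give the arylacetic acid.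

Step 12
Reactants: 21 2-[2-(benzyloxy)-4,5-dimethoxyphenyl]acetic acid; 7 (R)-4-benzyloxazolidin-2-one
Product: 23 (R)-4-benzyl-3-{2-[2-(benzyloxy)-4,5-dimethoxyphenyl]acetyl}oxazolidin-2-one, via mixed pivalic anhydride 22 (not isolated)
Conditions: t-BuCOCl, Et3N, THF, −20 °C; then 7, LiCl, rt
Reagents that add atoms: none
Why: N-acylation of the oxazolidinone through the mixed pivalic anhydride, as in step 5.

Step 13
Reactants: 23 (R)-4-benzyl-3-{2-[2-(benzyloxy)-4,5-dimethoxyphenyl]acetyl}oxazolidin-2-one; 17 (3R)-7-(benzyloxy)-3-[5-(benzyloxy)-2-(dimethoxymethyl)-3-methoxyphenyl]chroman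
Product: 24 (R)-4-benzyl-3-{(2S)-2-[2-(benzyloxy)-4,5-dimethoxyphenyl]-3-[4-(benzyloxy)-2-((3R)-7-(benzyloxy)chroman-3-yl)-6-methoxyphenyl]-3-methoxypropanoyl}oxazolidin-2-one (epimers at the methoxy-bearing carbon)
Conditions: 23, TiCl4, i-Pr2NEt, CH2Cl2, −78 °C; then 17, TiCl4, −78 → −40 °C
Reagents that add atoms: none
Why: SN1-type alkylation of the chelated chlorotitanium enolate of an Evans imide by the oxocarbenium ion released from the dimethyl acetal; attack on the face away from the auxiliary benzyl group should set the future C3 of the upper chroman, while the methoxy-bearing carbon is ionised later and need not be controlled.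

Step 14
Reactants: 24 the β-methoxy imide
Product: 25 (2R)-2-[2-(benzyloxy)-4,5-dimethoxyphenyl]-3-[4-(benzyloxy)-2-((3R)-7-(benzyloxy)chroman-3-yl)-6-methoxyphenyl]-3-methoxypropan-1-ol
Conditions: LiBH4, MeOH (1 equiv), THF, 0 °C
Reagents that add atoms: none
Why: reductive removal of the auxiliary gives the primary alcohol without touching the α-stereocentre.

Step 15
Reactants: 25 the primary alcohol; 26 3-(benzyloxy)phenol
Product: 27 1-(benzyloxy)-3-{[(2R)-2-[2-(benzyloxy)-4,5-dimethoxyphenyl]-3-[4-(benzyloxy)-2-((3R)-7-(benzyloxy)chroman-3-yl)-6-methoxyphenyl]-3-methoxypropyl]oxy}benzene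
Conditions: PPh3, DIAD, toluene, 0 °C → rt
Reagents that add atoms: none
Why: Mitsunobu etherification of the only free hydroxyl with the phenol forms the O1–C2 bond of the upper unit; the benzylic position is already a methyl ether and cannot compete.

Step 16
Reactants: 27 the aryl ether
Product: 28 (3R,4S)-7-(benzyloxy)-3-[2-(benzyloxy)-4,5-dimethoxyphenyl]-4-{4-(benzyloxy)-2-[(3R)-7-(benzyloxy)chroman-3-yl]-6-methoxyphenyl}chroman
Conditions: BF3·OEt2 (cat.), CH2Cl2, −40 → 0 °C
Reagents that add atoms: none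
Why: intramolecular Friedel–Crafts alkylation; ionisation of the benzylic methyl ether gives a cation stabilised by the ortho-methoxy/para-benzyloxy ring, the tethered ring attacks para to its benzyloxy group (six-membered closure, C4–C4a), and C4 should form trans to the C3 aryl group because both bulky aryl groups sit pseudo-equatorial in the chair-like transition state.

Step 17
Reactants: 28 the tetrabenzyl ether
Product: 29 (3R,4S)-3-(2-hydroxy-4,5-dimethoxyphenyl)-4-{4-hydroxy-2-[(3R)-7-hydroxychroman-3-yl]-6-methoxyphenyl}chroman-7-ol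
Conditions: H2 (1 atm), Pd/C, EtOAc/MeOH, rt
Reagents that add atoms: none
Why: hydrogenolysis of the four benzyl aryl ethers should free all phenols without affecting the methyl ethers, the chroman rings or the three stereocentres.

**Compound list**

1 | methyl 2-(3,5-dihydroxyphenyl)acetate | COC(=O)Cc1cc(O)cc(O)c1 | starting material
2 | methyl 2-(2-formyl-3,5-dihydroxyphenyl)acetate | COC(=O)Cc1cc(O)cc(O)c1C=O | intermediate
3 | methyl 2-[5-(benzyloxy)-2-formyl-3-hydroxyphenyl]acetate | COC(=O)Cc1cc(OCc2ccccc2)cc(O)c1C=O | intermediate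
4 | methyl 2-[5-(benzyloxy)-2-formyl-3-methoxyphenyl]acetate | COC(=O)Cc1cc(OCc2ccccc2)cc(OC)c1C=O | intermediate
5 | methyl 2-[5-(benzyloxy)-2-(dimethoxymethyl)-3-methoxyphenyl]acetate (not isolated) | COC(=O)Cc1cc(OCc2ccccc2)cc(OC)c1C(OC)OC | intermediate
6 | lithium 2-[5-(benzyloxy)-2-(dimethoxymethyl)-3-methoxyphenyl]acetate | [Li+].[O-]C(=O)Cc1cc(OCc2ccccc2)cc(OC)c1C(OC)OC | intermediate
7 | (R)-4-benzyloxazolidin-2-one | O=C1N[C@H](Cc2ccccc2)CO1 | starting material
8 | 2-[5-(benzyloxy)-2-(dimethoxymethyl)-3-methoxyphenyl]acetic pivalic anhydride (not isolated) | CC(C)(C)C(=O)OC(=O)Cc1cc(OCc2ccccc2)cc(OC)c1C(OC)OC | intermediate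
9 | (R)-4-benzyl-3-{2-[5-(benzyloxy)-2-(dimethoxymethyl)-3-methoxyphenyl]acetyl}oxazolidin-2-one | COC(OC)c1c(OC)cc(OCc2ccccc2)cc1CC(=O)N1[C@H](Cc2ccccc2)COC1=O | intermediate
10 | [4-(bromomethyl)phenoxy](tert-butyl)dimethylsilane | BrCc1ccc(O[Si](C)(C)C(C)(C)C)cc1 | starting material
11 | (R)-4-benzyl-3-{(2R)-2-[5-(benzyloxy)-2-(dimethoxymethyl)-3-methoxyphenyl]-3-[4-(tert-butyldimethylsilyloxy)phenyl]propanoyl}oxazolidin-2-one | COC(OC)c1c(OC)cc(OCc2ccccc2)cc1[C@@H](Cc1ccc(O[Si](C)(C)C(C)(C)C)cc1)C(=O)N1[C@H](Cc2ccccc2)COC1=O | intermediate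
12 | (2R)-2-[5-(benzyloxy)-2-(dimethoxymethyl)-3-methoxyphenyl]-3-[4-(tert-butyldimethylsilyloxy)phenyl]propan-1-ol (not isolated) | COC(OC)c1c(OC)cc(OCc2ccccc2)cc1[C@@H](Cc1ccc(O[Si](C)(C)C(C)(C)C)cc1)CO | intermediate
13 | 4-{(2R)-2-[5-(benzyloxy)-2-(dimethoxymethyl)-3-methoxyphenyl]-3-hydroxypropyl}phenol | COC(OC)c1c(OC)cc(OCc2ccccc2)cc1[C@@H](Cc1ccc(O)cc1)CO | intermediate
14 | 4-{(2R)-2-[5-(benzyloxy)-2-(dimethoxymethyl)-3-methoxyphenyl]-3-hydroxypropyl}-4-methoxycyclohexa-2,5-dien-1-one (not isolated) | COC(OC)c1c(OC)cc(OCc2ccccc2)cc1[C@@H](CC1(OC)C=CC(=O)C=C1)CO | intermediate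
15 | (3R)-3-[5-(benzyloxy)-2-(dimethoxymethyl)-3-methoxyphenyl]-4a-methoxy-2,3,4,4a,8,8a-hexahydro-7H-chromen-7-one, cis-fused, both ring-fusion diastereomers, ring-fusion centres left open in the SMILES (not isolated) | COC(OC)c1c(OC)cc(OCc2ccccc2)cc1[C@@H]1COC2CC(=O)C=CC2(OC)C1 | intermediate
16 | (3R)-3-[5-(benzyloxy)-2-(dimethoxymethyl)-3-methoxyphenyl]chroman-7-ol | COC(OC)c1c(OC)cc(OCc2ccccc2)cc1[C@@H]1COc2cc(O)ccc2C1 | intermediate
17 | (3R)-7-(benzyloxy)-3-[5-(benzyloxy)-2-(dimethoxymethyl)-3-methoxyphenyl]chroman | COC(OC)c1c(OC)cc(OCc2ccccc2)cc1[C@@H]1COc2cc(OCc3ccccc3)ccc2C1 | intermediate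
18 | 1-(2-hydroxy-4,5-dimethoxyphenyl)ethan-1-one | CC(=O)c1cc(OC)c(OC)cc1O | starting material
19 | 1-[2-(benzyloxy)-4,5-dimethoxyphenyl]ethan-1-one | CC(=O)c1cc(OC)c(OC)cc1OCc1ccccc1 | intermediate
20 | 2-[2-(benzyloxy)-4,5-dimethoxyphenyl]-1-morpholinoethane-1-thione (not isolated) | S=C(Cc1cc(OC)c(OC)cc1OCc1ccccc1)N1CCOCC1 | intermediate
21 | 2-[2-(benzyloxy)-4,5-dimethoxyphenyl]acetic acid | OC(=O)Cc1cc(OC)c(OC)cc1OCc1ccccc1 | intermediate
22 | 2-[2-(benzyloxy)-4,5-dimethoxyphenyl]acetic pivalic anhydride (not isolated) | CC(C)(C)C(=O)OC(=O)Cc1cc(OC)c(OC)cc1OCc1ccccc1 | intermediate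
23 | (R)-4-benzyl-3-{2-[2-(benzyloxy)-4,5-dimethoxyphenyl]acetyl}oxazolidin-2-one | O=C(Cc1cc(OC)c(OC)cc1OCc1ccccc1)N1[C@H](Cc2ccccc2)COC1=O | intermediate
24 | (R)-4-benzyl-3-{(2S)-2-[2-(benzyloxy)-4,5-dimethoxyphenyl]-3-[4-(benzyloxy)-2-((3R)-7-(benzyloxy)chroman-3-yl)-6-methoxyphenyl]-3-methoxypropanoyl}oxazolidin-2-one, epimers at C3 of the chain | O=C([C@@H](c1cc(OC)c(OC)cc1OCc1ccccc1)C(OC)c1c(OC)cc(OCc2ccccc2)cc1[C@@H]1COc2cc(OCc3ccccc3)ccc2C1)N1[C@H](Cc2ccccc2)COC1=O | intermediate
25 | (2R)-2-[2-(benzyloxy)-4,5-dimethoxyphenyl]-3-[4-(benzyloxy)-2-((3R)-7-(benzyloxy)chroman-3-yl)-6-methoxyphenyl]-3-methoxypropan-1-ol, epimers at C3 | OC[C@@H](c1cc(OC)c(OC)cc1OCc1ccccc1)C(OC)c1c(OC)cc(OCc2ccccc2)cc1[C@@H]1COc2cc(OCc3ccccc3)ccc2C1 | intermediate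
26 | 3-(benzyloxy)phenol | Oc1cccc(OCc2ccccc2)c1 | starting material
27 | 1-(benzyloxy)-3-{[(2R)-2-[2-(benzyloxy)-4,5-dimethoxyphenyl]-3-[4-(benzyloxy)-2-((3R)-7-(benzyloxy)chroman-3-yl)-6-methoxyphenyl]-3-methoxypropyl]oxy}benzene, epimers at C3 of the chain | c1cc(OCc2ccccc2)cc(OC[C@@H](c2cc(OC)c(OC)cc2OCc2ccccc2)C(OC)c2c(OC)cc(OCc3ccccc3)cc2[C@@H]2COc3cc(OCc4ccccc4)ccc3C2)c1 | intermediate
28 | (3R,4S)-7-(benzyloxy)-3-[2-(benzyloxy)-4,5-dimethoxyphenyl]-4-{4-(benzyloxy)-2-[(3R)-7-(benzyloxy)chroman-3-yl]-6-methoxyphenyl}chroman | COc1cc(OCc2ccccc2)c([C@@H]3COc4cc(OCc5ccccc5)ccc4[C@H]3c3c(OC)cc(OCc4ccccc4)cc3[C@@H]3COc4cc(OCc5ccccc5)ccc4C3)cc1OC | intermediate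
29 | (3R,4S)-3-(2-hydroxy-4,5-dimethoxyphenyl)-4-{4-hydroxy-2-[(3R)-7-hydroxychroman-3-yl]-6-methoxyphenyl}chroman-7-ol | COc1cc(O)c([C@@H]2COc3cc(O)ccc3[C@H]2c2c(OC)cc(O)cc2[C@@H]2COc3cc(O)ccc3C2)cc1OC | target

**Totals.** Total step count: 17. Longest linear sequence: 14 steps (steps 1–9 and 13–17).

**Steps most likely to fail**

Step 8. The dienone may collapse by loss of methanol to a para-quinone methide, or take up methanol intermolecularly instead of the tethered alcohol, and the electron-rich benzyloxy ring may be over-oxidised. The fallback sets out from 9 and rejoins the route at 17; it makes the same O1–C8a bond by intramolecular Buchwald–Hartwig etherification. Purchased 2-bromo-4-hydroxybenzaldehyde is benzylated (BnBr, K2CO3) to 4-(benzyloxy)-2-bromobenzaldehyde F1, reduced (NaBH4) to [4-(benzyloxy)-2-bromophenyl]methanol F2 and brominated (PBr3) to 4-(benzyloxy)-2-bromo-1-(bromomethyl)benzene F3. Alkylation of the sodium enolate of 9 with F3 under the conditions of step 6 should give the bromoaryl imide F4, and LiBH4 reduction the bromo alcohol F5. Pd(OAc)2, 2-(di-tert-butylphosphino)-1,1'-binaphthyl and Cs2CO3 in toluene at 80 °C should then close the aryl ether and give 17 directly.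

Step 13. Capture of the hindered, strongly stabilised oxocarbenium ion may be slow, and the adduct may lose methanol to the conjugated alkene, destroying the new stereocentre. The fallback sets out from 17 and 21 and rejoins at 28; it replaces the acetal alkylation by a boron aldol reaction. Hydrolysis of 17 (pyridinium tosylate, acetone/H2O) gives 4-(benzyloxy)-2-[(3R)-7-(benzyloxy)chroman-3-yl]-6-methoxybenzaldehyde F6. Acid 21 is attached to purchased (S)-4-benzyloxazolidin-2-one as in step 12 to give the (S)-imide F7; the enantiomeric auxiliary is needed because the boron aldol reaction uses the enolate face opposite to that of the chelated titanium alkylation. Bu2BOTf/i-Pr2NEt and F6 should give the syn-aldol adduct F8, LiBH4 the diol F9, and a Mitsunobu reaction with 26 at the primary hydroxyl the hydroxy ether F10. Under the conditions of step 16, F10 ionises at the benzylic alcohol and should close to 28.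

Step 16. The benzylic cation may lose the C3 proton or undergo a 1,2-hydride shift before ring closure, eroding the C3 configuration, and the ortho-benzyloxy oxygen may capture it first. The fallback sets out from 17 (through aldehyde F6), 26 and 23 and rejoins at 28; it forms C4–C4a before the C3 stereocentre exists, so that no cation is generated next to it. The bromomagnesium phenoxide of 26 (EtMgBr, toluene) should add ortho-selectively to F6 to give the ortho-hydroxybenzhydrol F11. TiCl4 ionises F11 to the ortho-quinone methide, which the chlorotitanium enolate of 23 should attack to give the Michael adduct imide F12, expected to lactonise with loss of the auxiliary to the dihydrocoumarin F13. LiBH4 reduces either to the phenol alcohol F14, and an intramolecular Mitsunobu reaction closes O1–C2 to give 28 together with any cis isomer F15. KOt-Bu in DMSO should equilibrate F15 to the trans compound 28 through the doubly benzylic C4 anion.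

**Further compounds**

F1 | step 8 | 4-(benzyloxy)-2-bromobenzaldehyde | O=Cc1ccc(OCc2ccccc2)cc1Br
F2 | step 8 | [4-(benzyloxy)-2-bromophenyl]methanol | OCc1ccc(OCc2ccccc2)cc1Br
F3 | step 8 | 4-(benzyloxy)-2-bromo-1-(bromomethyl)benzene | BrCc1ccc(OCc2ccccc2)cc1Br
F4 | step 8 | (R)-4-benzyl-3-{(2R)-2-[5-(benzyloxy)-2-(dimethoxymethyl)-3-methoxyphenyl]-3-[4-(benzyloxy)-2-bromophenyl]propanoyl}oxazolidin-2-one | COC(OC)c1c(OC)cc(OCc2ccccc2)cc1[C@@H](Cc1ccc(OCc2ccccc2)cc1Br)C(=O)N1[C@H](Cc2ccccc2)COC1=O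
F5 | step 8 | (2R)-2-[5-(benzyloxy)-2-(dimethoxymethyl)-3-methoxyphenyl]-3-[4-(benzyloxy)-2-bromophenyl]propan-1-ol | COC(OC)c1c(OC)cc(OCc2ccccc2)cc1[C@@H](Cc1ccc(OCc2ccccc2)cc1Br)CO
F6 | step 13 | 4-(benzyloxy)-2-[(3R)-7-(benzyloxy)chroman-3-yl]-6-methoxybenzaldehyde | O=Cc1c(OC)cc(OCc2ccccc2)cc1[C@@H]1COc2cc(OCc3ccccc3)ccc2C1
F7 | step 13 | (S)-4-benzyl-3-{2-[2-(benzyloxy)-4,5-dimethoxyphenyl]acetyl}oxazolidin-2-one | O=C(Cc1cc(OC)c(OC)cc1OCc1ccccc1)N1[C@@H](Cc2ccccc2)COC1=O
F8 | step 13 | (S)-4-benzyl-3-{(2S,3S)-2-[2-(benzyloxy)-4,5-dimethoxyphenyl]-3-[4-(benzyloxy)-2-((3R)-7-(benzyloxy)chroman-3-yl)-6-methoxyphenyl]-3-hydroxypropanoyl}oxazolidin-2-one | O=C([C@@H](c1cc(OC)c(OC)cc1OCc1ccccc1)[C@H](O)c1c(OC)cc(OCc2ccccc2)cc1[C@@H]1COc2cc(OCc3ccccc3)ccc2C1)N1[C@@H](Cc2ccccc2)COC1=O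
F9 | step 13 | (1S,2R)-2-[2-(benzyloxy)-4,5-dimethoxyphenyl]-1-[4-(benzyloxy)-2-((3R)-7-(benzyloxy)chroman-3-yl)-6-methoxyphenyl]propane-1,3-diol | OC[C@@H](c1cc(OC)c(OC)cc1OCc1ccccc1)[C@H](O)c1c(OC)cc(OCc2ccccc2)cc1[C@@H]1COc2cc(OCc3ccccc3)ccc2C1
F10 | step 13 | (1S,2R)-2-[2-(benzyloxy)-4,5-dimethoxyphenyl]-1-[4-(benzyloxy)-2-((3R)-7-(benzyloxy)chroman-3-yl)-6-methoxyphenyl]-3-[3-(benzyloxy)phenoxy]propan-1-ol | c1cc(OCc2ccccc2)cc(OC[C@@H](c2cc(OC)c(OC)cc2OCc2ccccc2)[C@H](O)c2c(OC)cc(OCc3ccccc3)cc2[C@@H]2COc3cc(OCc4ccccc4)ccc3C2)c1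
F11 | step 16 | 5-(benzyloxy)-2-{[4-(benzyloxy)-2-((3R)-7-(benzyloxy)chroman-3-yl)-6-methoxyphenyl](hydroxy)methyl}phenol, carbinol epimers | OC(c1ccc(OCc2ccccc2)cc1O)c1c(OC)cc(OCc2ccccc2)cc1[C@@H]1COc2cc(OCc3ccccc3)ccc2C1
F12 | step 16 | (R)-4-benzyl-3-{(2R)-2-[2-(benzyloxy)-4,5-dimethoxyphenyl]-3-[4-(benzyloxy)-2-hydroxyphenyl]-3-[4-(benzyloxy)-2-((3R)-7-(benzyloxy)chroman-3-yl)-6-methoxyphenyl]propanoyl}oxazolidin-2-one, epimers at C3 of the chain | O=C([C@@H](c1cc(OC)c(OC)cc1OCc1ccccc1)C(c1ccc(OCc2ccccc2)cc1O)c1c(OC)cc(OCc2ccccc2)cc1[C@@H]1COc2cc(OCc3ccccc3)ccc2C1)N1[C@H](Cc2ccccc2)COC1=O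
F13 | step 16 | (3R)-7-(benzyloxy)-3-[2-(benzyloxy)-4,5-dimethoxyphenyl]-4-{4-(benzyloxy)-2-[(3R)-7-(benzyloxy)chroman-3-yl]-6-methoxyphenyl}chroman-2-one, epimers at C4 | O=C1Oc2cc(OCc3ccccc3)ccc2C(c2c(OC)cc(OCc3ccccc3)cc2[C@@H]2COc3cc(OCc4ccccc4)ccc3C2)[C@@H]1c1cc(OC)c(OC)cc1OCc1ccccc1
F14 | step 16 | 5-(benzyloxy)-2-{(2R)-2-[2-(benzyloxy)-4,5-dimethoxyphenyl]-1-[4-(benzyloxy)-2-((3R)-7-(benzyloxy)chroman-3-yl)-6-methoxyphenyl]-3-hydroxypropyl}phenol, epimers at C1 of the chain | OC[C@@H](c1cc(OC)c(OC)cc1OCc1ccccc1)C(c1ccc(OCc2ccccc2)cc1O)c1c(OC)cc(OCc2ccccc2)cc1[C@@H]1COc2cc(OCc3ccccc3)ccc2C1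
F15 | step 16 | (3R,4R)-7-(benzyloxy)-3-[2-(benzyloxy)-4,5-dimethoxyphenyl]-4-{4-(benzyloxy)-2-[(3R)-7-(benzyloxy)chroman-3-yl]-6-methoxyphenyl}chroman (cis isomer of 28) | COc1cc(OCc2ccccc2)c([C@@H]3COc4cc(OCc5ccccc5)ccc4[C@@H]3c3c(OC)cc(OCc4ccccc4)cc3[C@@H]3COc4cc(OCc5ccccc5)ccc4C3)cc1OC
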